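## Retrosynthetic overview

1. Target 12 ⇐ bis-pivalate 9 by ester cleavage only.
2. 9 ⇐ meso cis-3,4-dibenzyltetrahydrofuran 8 by hydroxylation of one benzylic C–H; this single C–O bond desymmetrises 8 and fixes all three stereocentres.
3. 8 ⇐ exocyclic diene 6 by cis-hydrogenation; 6 ⇐ 1,6-diyne 5 by reductive cyclisation. The tetrahydrofuran ring is the only ring built; both arenes are bought.
4. 5 ⇐ two aryl bromides 2 (from 5-bromo-2-methoxyphenol 1) and dipropargyl ether 3 by twofold Sonogashira coupling.

Assumption: the target is taken exactly as drawn, a cis-3,4-disubstituted tetrahydrofuran (ring C3 S, ring C4 R) with an (S)-carbinol; both aryl groups are 3-hydroxy-4-methoxyphenyl, so the compound lacking the carbinol OH is meso.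

Assumption: the sense of induction of the new hydroxylation (step 5) cannot be predicted with certainty; the catalyst is written as (S,S), and its mirror image is used if a pilot run shows the opposite sense.

Abbreviation: (S,S)-TIPSpdp = (2S,2'S)-1,1'-bis{[5-(triisopropylsilyl)pyridin-2-yl]methyl}-2,2'-bipyrrolidine. Lignan locants used below: C7 = carbinol carbon, C8 = ring C3, C8' = ring C4.

## Route

Step 1
Reactants: 1 5-bromo-2-methoxyphenol
Product: 2 5-bromo-2-methoxyphenyl pivalate
Conditions: PivCl (1.2 equiv), Et3N (1.5 equiv), DMAP (5 mol %), CH2Cl2, 0 → 25 °C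
Reagents that add atoms: pivaloyl chloride, CC(C)(C)C(=O)Cl
Why: DMAP-catalysed O-acylation (nucleophilic acyl substitution) masks the phenol as a hindered, mildly electron-withdrawing ester that survives Pd, Rh, H2 and the later oxidation and tempers the arene toward ring oxidation.

Step 2
Reactants: 2 5-bromo-2-methoxyphenyl pivalate (2.1 equiv); 3 dipropargyl ether
Product: 5 bis{3-[4-methoxy-3-(pivaloyloxy)phenyl]prop-2-yn-1-yl} ether, via mono-coupled diyne 4 (not isolated)
Conditions: Pd(PhCN)2Cl2 (3 mol %), [HP(t-Bu)3]BF4 (6 mol %), CuI (2 mol %), HN(i-Pr)2, 1,4-dioxane, 25 °C, degassed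
Reagents that add atoms: none
Why: Twofold Sonogashira coupling, in which the bulky electron-rich phosphine lets the electron-rich aryl bromide undergo oxidative addition at room temperature and the hindered amine leaves the aryl pivalate untouched.

Step 3
Reactants: 5 bis{3-[4-methoxy-3-(pivaloyloxy)phenyl]prop-2-yn-1-yl} ether
Product: 6 (3Z,4Z)-3,4-bis[4-methoxy-3-(pivaloyloxy)benzylidene]tetrahydrofuran
Conditions: Rh(cod)2OTf (5 mol %), rac-BINAP (5 mol %), H2 (1 atm), ClCH2CH2Cl, 25 °C
Reagents that add atoms: none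
Why: Rhodium-catalysed hydrogen-mediated reductive cyclisation of a 1,6-diyne (oxidative cyclisation to a rhodacyclopentadiene, then hydrogenolysis of both Rh–C bonds with retention) forms the C3–C4 bond and the five-membered ring with both aryl groups pointing outward, and creates no stereocentre.

Step 4
Reactants: 6 (3Z,4Z)-3,4-bis[4-methoxy-3-(pivaloyloxy)benzylidene]tetrahydrofuran
Product: 8 meso-(3R,4S)-3,4-bis[4-methoxy-3-(pivaloyloxy)benzyl]tetrahydrofuran, via half-reduced alkene 7 (not isolated)
Conditions: 10% Pd/C, H2 (4 bar), EtOAc, 25 °C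
Reagents that add atoms: none
Why: Heterogeneous syn-hydrogenation, in which the second H2 is delivered to the face of alkene 7 anti to the existing benzyl group so that the new benzyl group ends up cis (any 2,5-dihydrofuran or furan isomer formed on Pd also gives cis by syn addition), and the cis product is the achiral meso compound.

Step 5
Reactants: 8 meso-(3R,4S)-3,4-bis[4-methoxy-3-(pivaloyloxy)benzyl]tetrahydrofuran
Product: 9 5-{(S)-hydroxy[(3S,4R)-4-(4-methoxy-3-(pivaloyloxy)benzyl)tetrahydrofuran-3-yl]methyl}-2-methoxyphenyl pivalate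
Conditions: [Mn(OTf)2((S,S)-TIPSpdp)] (3 mol %), 30% aq H2O2 (1.2 equiv, syringe pump), c-PrCO2H (2 equiv), CF3CH2OH/(CF3)2CHOH 4:1, −35 °C, stopped at about 70% conversion, NaHCO3/Na2S2O3 quench
Reagents that add atoms: hydrogen peroxide, OO
Why: Proposed new method: a chiral electrophilic pentavalent manganese oxo species abstracts one of the four benzylic hydrogens of meso 8 and returns OH by stereoretentive rebound, its silyl-walled pocket choosing both the enantiotopic CH2Ar group and the diastereotopic hydrogen, which sets C7 (S) and thereby fixes ring C3 (S) and C4 (R), while the fluorinated alcohol hydrogen-bonds to the ring oxygen and to the new carbinol (switching off the α-oxy C–H bonds and over-oxidation to ketone) and the minor enantiomer is skimmed off by a faster second hydroxylation at its remaining matched benzylic group; the closest known reaction type is manganese aminopyridine-catalysed enantioselective benzylic and methylene C–H hydroxylation with H2O2 in fluorinated alcohols, which has not been shown as an enantiotopic-group-selective desymmetrisation of a meso bis-benzylic ether.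

Step 6
Reactants: 9 5-{(S)-hydroxy[(3S,4R)-4-(4-methoxy-3-(pivaloyloxy)benzyl)tetrahydrofuran-3-yl]methyl}-2-methoxyphenyl pivalate
Product: 12 (S)-(3-hydroxy-4-methoxyphenyl)[(3S,4R)-4-(3-hydroxy-4-methoxybenzyl)tetrahydrofuran-3-yl]methanol, via benzyl-side mono-pivalate 10 (not isolated), via carbinol-side mono-pivalate 11 (not isolated)
Conditions: N2H4·H2O (6 equiv), THF/MeOH 1:1, 25 → 40 °C
Reagents that add atoms: none
Why: Hydrazinolysis of the two aryl esters (acyl transfer to an α-effect nucleophile) frees both phenols under non-acidic conditions, so the acid-labile p-methoxybenzylic carbinol neither ionises nor epimerises and no stereocentre is touched.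

## Compound list

1 | 5-bromo-2-methoxyphenol | COc1ccc(Br)cc1O | starting material
2 | 5-bromo-2-methoxyphenyl pivalate | COc1ccc(Br)cc1OC(=O)C(C)(C)C | intermediate
3 | dipropargyl ether, 3-(prop-2-yn-1-yloxy)prop-1-yne | C#CCOCC#C | starting material
4 | 2-methoxy-5-[3-(prop-2-yn-1-yloxy)prop-1-yn-1-yl]phenyl pivalate (mono-coupled diyne) | COc1ccc(C#CCOCC#C)cc1OC(=O)C(C)(C)C | intermediate
5 | bis{3-[4-methoxy-3-(pivaloyloxy)phenyl]prop-2-yn-1-yl} ether | COc1ccc(C#CCOCC#Cc2ccc(OC)c(OC(=O)C(C)(C)C)c2)cc1OC(=O)C(C)(C)C | intermediate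
6 | (3Z,4Z)-3,4-bis[4-methoxy-3-(pivaloyloxy)benzylidene]tetrahydrofuran | COc1ccc(/C=C2\COC/C2=C\c2ccc(OC)c(OC(=O)C(C)(C)C)c2)cc1OC(=O)C(C)(C)C | intermediate
7 | racemic (Z)-3-[4-methoxy-3-(pivaloyloxy)benzyl]-4-[4-methoxy-3-(pivaloyloxy)benzylidene]tetrahydrofuran (half-reduced alkene) | COc1ccc(CC2COC/C2=C\c2ccc(OC)c(OC(=O)C(C)(C)C)c2)cc1OC(=O)C(C)(C)C | intermediate
8 | meso-(3R,4S)-3,4-bis[4-methoxy-3-(pivaloyloxy)benzyl]tetrahydrofuran (cis) | COc1ccc(C[C@H]2COC[C@H]2Cc2ccc(OC)c(OC(=O)C(C)(C)C)c2)cc1OC(=O)C(C)(C)C | intermediate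
9 | 5-{(S)-hydroxy[(3S,4R)-4-(4-methoxy-3-(pivaloyloxy)benzyl)tetrahydrofuran-3-yl]methyl}-2-methoxyphenyl pivalate | COc1ccc(C[C@H]2COC[C@H]2[C@H](O)c2ccc(OC)c(OC(=O)C(C)(C)C)c2)cc1OC(=O)C(C)(C)C | intermediate
10 | 5-{[(3R,4S)-4-[(S)-hydroxy(3-hydroxy-4-methoxyphenyl)methyl]tetrahydrofuran-3-yl]methyl}-2-methoxyphenyl pivalate (benzyl-side mono-pivalate) | COc1ccc(C[C@H]2COC[C@H]2[C@H](O)c2ccc(OC)c(O)c2)cc1OC(=O)C(C)(C)C | intermediate
11 | 5-{(S)-hydroxy[(3S,4R)-4-(3-hydroxy-4-methoxybenzyl)tetrahydrofuran-3-yl]methyl}-2-methoxyphenyl pivalate (carbinol-side mono-pivalate) | COc1ccc(C[C@H]2COC[C@H]2[C@H](O)c2ccc(OC)c(OC(=O)C(C)(C)C)c2)cc1O | intermediate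
12 | (S)-(3-hydroxy-4-methoxyphenyl)[(3S,4R)-4-(3-hydroxy-4-methoxybenzyl)tetrahydrofuran-3-yl]methanol | COc1ccc(C[C@H]2COC[C@H]2[C@H](O)c2ccc(OC)c(O)c2)cc1O | target

## Step count

Total steps: 6. Longest linear sequence: 6 (1 → 2 → 5 → 6 → 8 → 9 → 12).

## Steps most likely to fail

**Step 5 (the proposed new hydroxylation).** Risks:
- oxidation at the ring α-oxy C–H bonds or on the arenes;
- abstraction of the wrong diastereotopic hydrogen, giving the C7 epimer;
- insufficient discrimination between the two enantiotopic benzyl groups;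
- ionisation of the p-methoxybenzylic alcohol in the fluorinated solvent, hence the low temperature and basic quench.

Fallback with known chemistry, setting out from 8 and returning at 9: treat 8 with DDQ (2.2 equiv) in wet 1,4-dioxane at 25–50 °C, stopping at partial conversion and recycling 8. This gives the racemic cis mono-ketone F1 by the known hydride-abstraction oxidation of p-methoxybenzylic positions. Reduce F1 with Me-CBS oxazaborolidine (of the enantiomeric series that gives the S configuration at C7) and BH3·SMe2 in THF at −20 °C, with the aryl group acting as the large substituent. Reagent control turns both ketone enantiomers into (S)-carbinols, namely 9 and its ring-enantiomeric diastereomer F2, which are separated by chromatography (at most 50% of F1 becomes 9). The C7 configuration is confirmed by Mosher ester analysis.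

**Step 3 (rhodium reductive cyclisation).** Risks: plain alkyne hydrogenation, or [2+2+2] oligomerisation of the diaryl diyne.

Fallback, setting out from 2 and returning at 8, which replaces ring construction by cross-coupling onto a preformed furan: convert 2 with Mg turnings, LiCl and ZnCl2 in THF at 25 °C into the arylzinc chloride F3. Couple it twice under Pd(PPh3)4 catalysis (THF, 50 °C, Negishi coupling) with 3,4-bis(chloromethyl)furan F4, made from commercial furan-3,4-diyldimethanol (OCc1cocc1CO) with SOCl2 in CH2Cl2 at 0 °C. This gives 3,4-bis[4-methoxy-3-(pivaloyloxy)benzyl]furan F5. Hydrogenate the furan over 10% Pd/C (H2 30 bar, EtOAc/AcOH, 50 °C); both H2 molecules add to one face, giving cis-8.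

**Step 4 (hydrogenation of the diene).** Risks: palladium-induced isomerisation to a furan that stalls, hydrogenolysis of the allylic C–O bonds, or leakage to the trans isomer.

Fallback, setting out from 6 and returning at 8: carry out a 1,4-hydrogenation of the s-cis diene with (naphthalene)Cr(CO)3 (10 mol %) under H2 (50 bar) in acetone at 40 °C. This gives 3,4-bis[4-methoxy-3-(pivaloyloxy)benzyl]-2,5-dihydrofuran F6. Hydrogenate its tetrasubstituted ring alkene with [Ir(cod)(PCy3)(py)]PF6 (5 mol %) under H2 (10 bar) in CH2Cl2 at 25 °C. Syn addition across the ring alkene can only give cis-8, and this homogeneous catalyst does not cleave allylic ethers.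

## Further compounds

F1 | step 5 | racemic cis mono-ketone, [4-(4-methoxy-3-(pivaloyloxy)benzyl)tetrahydrofuran-3-yl][4-methoxy-3-(pivaloyloxy)phenyl]methanone, (3S,4R)/(3R,4S), one enantiomer drawn | COc1ccc(C[C@H]2COC[C@H]2C(=O)c2ccc(OC)c(OC(=O)C(C)(C)C)c2)cc1OC(=O)C(C)(C)C
F2 | step 5 | 5-{(S)-hydroxy[(3R,4S)-4-(4-methoxy-3-(pivaloyloxy)benzyl)tetrahydrofuran-3-yl]methyl}-2-methoxyphenyl pivalate (diastereomer of 9) | COc1ccc(C[C@@H]2COC[C@@H]2[C@H](O)c2ccc(OC)c(OC(=O)C(C)(C)C)c2)cc1OC(=O)C(C)(C)C
F3 | step 3 | [4-methoxy-3-(pivaloyloxy)phenyl]zinc chloride | COc1ccc([Zn]Cl)cc1OC(=O)C(C)(C)C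
F4 | step 3 | 3,4-bis(chloromethyl)furan | ClCc1cocc1CCl
F5 | step 3 | 3,4-bis[4-methoxy-3-(pivaloyloxy)benzyl]furan | COc1ccc(Cc2cocc2Cc2ccc(OC)c(OC(=O)C(C)(C)C)c2)cc1OC(=O)C(C)(C)C
F6 | step 4 | 3,4-bis[4-methoxy-3-(pivaloyloxy)benzyl]-2,5-dihydrofuran | COc1ccc(CC2=C(Cc3ccc(OC)c(OC(=O)C(C)(C)C)c3)COC2)cc1OC(=O)C(C)(C)C
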